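Of the partner charged to the alder run, 42.7% ends as uncatalysed product and target, and both readings are level from 12.0 min. The reckoning here therefore takes partner as the limiting reagent, with the rest of it leaving one for one with second substrate through the catalyst.

all flasks: partner 0.0266 M; free catalyst 56 µM

|  | starting material | second substrate | temperature | remark | time |
|---|---|---|---|---|---|
| alder | 0.028 M | 0.028 M | 85 °C | run made earlier |  |
| oak | 0.039 M | 0.028 M | 96 °C | run made earlier |  |
| ash | 0.062 M | 0.028 M | 85 °C | run made earlier |  |
| cedar | 0.028 M | 0.042 M | 96 °C | run made earlier |  |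
| east | 0.028 M (in portions, 5, over 12 min) | 0.0280 M | 90 °C | first portion at the start, last at 12 min | 30 min |
| north-west | 0.028 M (fed, over 12 min) | 0.0280 M | 90 °C | all else is in the flask from the start; the feed brings no volume worth counting | 30 min |
| north-east | 0.028 M | 0.0280 M (fed, over 12 min) | 90 °C | all else is in the flask from the start; the feed brings no volume worth counting | 30 min |
| south | 0.028 M (fed, over 12 min) | 0.0280 M |  | the addition at 50 °C, then warmed to 90 °C; the feed brings no volume worth counting | 30 min |

- alder (time / min: uncatalysed product / %, target / %): 6.00: 29.8, 8.5; 12.0: 31.6, 8.7; 20.0: 31.6, 8.4; 25.0: 31.3, 8.6; 30.0: 31.6, 9.0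
- oak (time / min: uncatalysed product / %, target / %): 2.50: 27.2, 4.6; 5.00: 30.9, 5.6; 8.00: 31.2, 5.6; 15.0: 31.1, 4.8; 30.0: 31.5, 5.2
- ash (time / min: uncatalysed product / %, target / %): 2.50: 18.8, 2.7; 8.00: 25.6, 3.7; 15.0: 25.6, 3.3; 20.0: 25.4, 3.7; 30.0: 24.9, 3.5
- cedar (time / min: uncatalysed product / %, target / %): 2.50: 25.7, 5.2; 5.00: 28.2, 5.7; 8.00: 28.6, 5.0; 15.0: 28.9, 5.9; 30.0: 28.8, 5.4

(each reading ± 0.3 percentage points)



* the flask that comes out highest in amount of uncatalysed product, in percent of the starting material charged; "all alike" if 1.5 percentage points covers them all (east / north-west / north-east / south / all alike)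
* amount of uncatalysed product at the end, in percent of the starting material charged, east
* amount of uncatalysed product at the end, in percent of the starting material charged, north-west
* amount of uncatalysed product at the end, in percent of the starting material charged, north-east
* amount of uncatalysed product at the end, in percent of the starting material charged, south

The approach to the plateau gives time constants: the rates are 0.478 min⁻¹ in alder and 0.797 min⁻¹ in oak. Each rate, scaled by the uncatalysed product's share of partner and taken as a geometric mean across 85 °C and 96 °C, gives a drain of partner at 90 °C, reckoned as first order at the full charge of starting material, κ = 0.205 min⁻¹; with 0.028 M of starting material against 0.0266 M of partner, this constant is a rough simplification.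

In north-east the second substrate is assumed to be spent as it arrives, so the feed takes a fraction g = 0.0877 min⁻¹ of the partner charge each minute. With x the fraction of partner left, dx/dt = −g − κx, and x reaches zero at the partner stop time, ln(1 + κ/g)/κ = 5.88 min. This falls within the feed. The part not drained by the feed, 48.4% of the partner, is counted here as uncatalysed product, with target left out of this rough balance, which gives 46.0% of the starting material charged.

The forecast, reckoned on its own grounds, names north-east and gives 37% for east, 39% for north-west, 45% for north-east and 33.5% for south, saying “Feeding second substrate removes the competitor”.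

The flasks give 10.5% in east, 8.71% in north-west, 44.9% in north-east and 22.5% in south, so north-east stands highest.

    partner + catalyst intermediate A → free catalyst + target (k = 19.9 M⁻¹ s⁻¹, Ea = 35.0 kJ mol⁻¹)
    partner + catalyst intermediate B → free catalyst + second product (k = 479 M⁻¹ s⁻¹, Ea = 52.0 kJ mol⁻¹)
    starting material + free catalyst ⇌ catalyst intermediate A (K = 77.0 M⁻¹, k = 389 M⁻¹ s⁻¹, Ea = 51.0 kJ mol⁻¹, ΔH = −13.0 kJ mol⁻¹)
    starting material + partner → uncatalysed product (k = 0.109 M⁻¹ s⁻¹, Ea = 56.0 kJ mol⁻¹)
    second substrate + free catalyst ⇌ catalyst intermediate B (K = 2300 M⁻¹, k = 110 M⁻¹ s⁻¹, Ea = 37.0 kJ mol⁻¹, ΔH = 21.0 kJ mol⁻¹)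
    (constants at 90 °C)

The reckoning's 46.0% for north-east lies near the flask's 44.9%, but the split of partner differs: north-east sends 38.9% of its partner to second product against the reckoned 51.6%, and 13.8% to target against none reckoned, so the closeness is no check. The neighbouring flask is north-east with 0.011 M of partner, where the feed takes 0.212 min⁻¹ of the partner charge each minute. Its stop time is 3.30 min, which gives 11.8% of uncatalysed product, while that flask, with partner at 0%, gives 18.7%.

(The earlier runs and the new flask come from a simulation on assumed constants; scatter was added.)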